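**Retrosynthetic overview**

Side-chain numbering: ArO–C1'H2–C2'H(OH)–C3'(CH3)(OH)–C4'H2–C5'H(O5')–C6'H2–C7'(=C8'H2)–C9'(=O)–O5'. The plan rests on the five-membered ring O5'–C5'–C6'–C7'–C9' with its exocyclic C7'=C8' bond: without the C9' carbonyl oxygen it is a 2-substituted 4-methylenetetrahydrofuran, which is trimethylenemethane added across the C5'=O of an aldehyde.
Disconnections, backwards: acetonide off; C9'=O by allylic oxidation of the cyclic allyl ether; C1'–OAr by Mitsunobu etherification with umbelliferone; C5'–C6' and O5'–C9' by the palladium (3+2) cycloaddition onto the C5' aldehyde.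
The aldehyde comes from a terminal alkene. The anti-2',3'-diol comes from the (2R,3R)-epoxide of (2E)-3-methylhexa-2,5-dien-1-ol by hydrolysis with inversion at C3', and the dienol from pent-1-en-4-yne by carboalumination.
Ring order: dioxolane (protecting ring, step 5), then the oxolane (step 7), which becomes the lactone in step 10; the coumarin bicycle arrives intact with umbelliferone in step 9.

Key step: step 7

Remark: the coumarin C3=C4 bond is itself an acceptor for palladium–trimethylenemethane, so C1'–O is carried as a TBDPS ether through the cycloaddition and umbelliferone is attached afterwards; the ligand antipode that gives (5'S) has to be found by trial.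

**Route**

Step 1
Reactants: 1 pent-1-en-4-yne
Product: 4 (2E)-3-methylhexa-2,5-dien-1-ol, via dimethyl[(1E)-2-methylpenta-1,4-dien-1-yl]alane 2 (not isolated), via lithium butyl(dimethyl)[(1E)-2-methylpenta-1,4-dien-1-yl]aluminate 3 (not isolated)
Conditions: Me3Al, Cp2ZrCl2 (cat.), CH2Cl2, 0 °C to rt; volatiles removed; n-BuLi, THF, −78 to 0 °C; (CH2O)n, rt; aq. HCl
Reagents that add atoms: trimethylaluminium, C[Al](C)C; paraformaldehyde (as formaldehyde), C=O
Why: Negishi zirconium-catalysed carboalumination adds CH3 and Al syn across the terminal alkyne with the methyl on the internal carbon (the isolated alkene reacts far more slowly), and the derived aluminate transfers the alkenyl group to formaldehyde with retention, so the trisubstituted alkene should be E.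

Step 2
Reactants: 4 (2E)-3-methylhexa-2,5-dien-1-ol
Product: 5 [(2R,3R)-3-methyl-3-(prop-2-en-1-yl)oxiran-2-yl]methanol
Conditions: Ti(OiPr)4 (10 mol%), D-(−)-diethyl tartrate (12 mol%), t-BuOOH, 4 Å molecular sieves, CH2Cl2, −20 °C
Reagents that add atoms: tert-butyl hydroperoxide, CC(C)(C)OO
Why: Katsuki–Sharpless asymmetric epoxidation acts only on the allylic-alcohol alkene, and with D-(−)-diethyl tartrate an (E)-3-methylalk-2-en-1-ol of the geraniol type should give the (2R,3R)-epoxide under reagent control, fixing C2' and C3' from one face.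

Step 3
Reactants: 5 [(2R,3R)-3-methyl-3-(prop-2-en-1-yl)oxiran-2-yl]methanol
Product: 6 tert-butyl{[(2R,3R)-3-methyl-3-(prop-2-en-1-yl)oxiran-2-yl]methoxy}diphenylsilane
Conditions: TBDPSCl, imidazole, CH2Cl2, 0 °C to rt
Reagents that add atoms: tert-butyl(chloro)diphenylsilane, CC(C)(C)[Si](Cl)(c1ccccc1)c1ccccc1
Why: Standard silylation of the primary alcohol; the bulky silyl ether should survive the dilute acid, osmium and palladium steps that follow and keeps the C1' oxygen masked.

Step 4
Reactants: 6 tert-butyl{[(2R,3R)-3-methyl-3-(prop-2-en-1-yl)oxiran-2-yl]methoxy}diphenylsilane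
Product: 7 (2R,3S)-1-[(tert-butyldiphenylsilyl)oxy]-3-methylhex-5-ene-2,3-diol
Conditions: HClO4 (5 mol%), THF/H2O 3:1, 0 °C to rt
Reagents that add atoms: water, O
Why: Acid-catalysed epoxide hydrolysis: water attacks the protonated trisubstituted epoxide at the tertiary C3', which carries most of the positive charge, from the back (borderline SN2), so C3' is inverted to S while C2' keeps its oxygen and its R configuration, giving the 2',3'-anti diol.

Step 5
Reactants: 7 (2R,3S)-1-[(tert-butyldiphenylsilyl)oxy]-3-methylhex-5-ene-2,3-diol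
Product: 8 tert-butyl{[(4R,5S)-2,2,5-trimethyl-5-(prop-2-en-1-yl)-1,3-dioxolan-4-yl]methoxy}diphenylsilane
Conditions: 2,2-dimethoxypropane, CSA (cat.), CH2Cl2, rt
Reagents that add atoms: 2,2-dimethoxypropane, COC(C)(C)OC
Why: Acid-catalysed transketalisation closes the 1,3-dioxolane over the secondary and tertiary hydroxyls, the only diol present, and protects both before the oxidising and palladium steps.

Step 6
Reactants: 8 tert-butyl{[(4R,5S)-2,2,5-trimethyl-5-(prop-2-en-1-yl)-1,3-dioxolan-4-yl]methoxy}diphenylsilane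
Product: 10 2-[(4S,5R)-5-{[(tert-butyldiphenylsilyl)oxy]methyl}-2,2,4-trimethyl-1,3-dioxolan-4-yl]acetaldehyde, via vicinal diol 9 (not isolated)
Conditions: OsO4 (2 mol%), NaIO4, 2,6-lutidine, dioxane/H2O 3:1, rt
Reagents that add atoms: osmium tetroxide, O=[Os](=O)(=O)=O; sodium periodate (restores the osmium oxo groups), [Na+].[O-]I(=O)(=O)=O
Why: Lemieux–Johnson oxidation: osmylation of the only alkene and periodate cleavage of diol 9 should give the C5' aldehyde, with 2,6-lutidine suppressing side reactions and no stereocentre touched.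

Step 7
Reactants: 10 2-[(4S,5R)-5-{[(tert-butyldiphenylsilyl)oxy]methyl}-2,2,4-trimethyl-1,3-dioxolan-4-yl]acetaldehyde; 11 2-[(trimethylsilyl)methyl]allyl acetate
Product: 14 tert-butyl{[(4R,5S)-2,2,5-trimethyl-5-{[(2S)-4-methylideneoxolan-2-yl]methyl}-1,3-dioxolan-4-yl]methoxy}diphenylsilane, via palladium–trimethylenemethane zwitterion 12 (not isolated), via alkoxide π-allylpalladium adduct 13 (not isolated)
Conditions: Pd(dba)2 [bis(dibenzylideneacetone)palladium] (5 mol%), BINOL-derived phosphoramidite with a trans-2,5-diarylpyrrolidine amine part (10 mol%), In(acac)3 (10 mol%), toluene, 50 °C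
Reagents that add atoms: none
Why: Zerovalent palladium ionises the allylic acetate of 11 and the acetate removes the silyl group to give zwitterion 12, whose carbanionic carbon adds to the In(acac)3-activated aldehyde (C5'–C6') to give alkoxide 13, which then attacks the π-allyl terminus (O5'–C9'), a stepwise (3+2) cycloaddition. The closest known reaction is the palladium-catalysed trimethylenemethane cycloaddition to aldehydes with tin or indium co-catalysts, established for aliphatic aldehydes without ligand control and with chiral phosphoramidites mainly for aryl aldehydes. The oxolane ring (O5', C5', C6', C7', C9') closes by 5-exo attack of the alkoxide oxygen on the π-allylpalladium unit, leaving C7'=C8' exocyclic. The new centre C5' (S, 1,3-syn to the C3' oxygen) must be set by the chiral ligand on palladium, because the quaternary C3' centre gives little 1,3-induction; both ligand antipodes are tried to find the matched pair. The step needs carbonyl addition to outrun deprotonation at C4' and β-elimination of the C3' oxygen; the indium co-catalyst, the near-neutral medium and the poor leaving ability of the ketal oxygen should secure this. No competing acceptor is present, since the C1' oxygen carries a silyl group and not the coumarin.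

Step 8
Reactants: 14 tert-butyl{[(4R,5S)-2,2,5-trimethyl-5-{[(2S)-4-methylideneoxolan-2-yl]methyl}-1,3-dioxolan-4-yl]methoxy}diphenylsilane
Product: 15 [(4R,5S)-2,2,5-trimethyl-5-{[(2S)-4-methylideneoxolan-2-yl]methyl}-1,3-dioxolan-4-yl]methanol
Conditions: TBAF, THF, 0 °C to rt
Reagents that add atoms: none
Why: Fluoride-mediated desilylation driven by the strong Si–F bond; the acetonide and the cyclic allyl ether are inert to TBAF.

Step 9
Reactants: 15 [(4R,5S)-2,2,5-trimethyl-5-{[(2S)-4-methylideneoxolan-2-yl]methyl}-1,3-dioxolan-4-yl]methanol; 16 umbelliferone (7-hydroxy-2H-chromen-2-one)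
Product: 17 7-{[(4R,5S)-2,2,5-trimethyl-5-{[(2S)-4-methylideneoxolan-2-yl]methyl}-1,3-dioxolan-4-yl]methoxy}-2H-chromen-2-one
Conditions: PPh3, DIAD, THF, 0 °C to rt
Reagents that add atoms: none
Why: Mitsunobu etherification: the primary alcohol is activated as an alkoxyphosphonium ion and displaced at the CH2 carbon C1' by the acidic phenol, so no stereocentre is involved and no base is present that would open the coumarin lactone.

Step 10
Reactants: 17 7-{[(4R,5S)-2,2,5-trimethyl-5-{[(2S)-4-methylideneoxolan-2-yl]methyl}-1,3-dioxolan-4-yl]methoxy}-2H-chromen-2-one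
Product: 18 7-{[(4R,5S)-2,2,5-trimethyl-5-{[(2S)-4-methylidene-5-oxooxolan-2-yl]methyl}-1,3-dioxolan-4-yl]methoxy}-2H-chromen-2-one
Conditions: CrO3, pyridine (CrO3·2py formed in situ, excess), CH2Cl2, rt
Reagents that add atoms: chromium trioxide, O=[Cr](=O)=O
Why: Allylic oxidation with the CrO3–pyridine complex (Collins reagent) at C9'H2, the only CH2 that is both allylic and next to the ring oxygen, should turn the cyclic allyl ether into the α-methylene-γ-lactone, a conversion known for 2-substituted 4-methylenetetrahydrofurans; C5' is not touched.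

Step 11
Reactants: 18 7-{[(4R,5S)-2,2,5-trimethyl-5-{[(2S)-4-methylidene-5-oxooxolan-2-yl]methyl}-1,3-dioxolan-4-yl]methoxy}-2H-chromen-2-one
Product: 19 7-{[(2R,3S)-2,3-dihydroxy-3-methyl-4-[(2S)-4-methylidene-5-oxooxolan-2-yl]butyl]oxy}-2H-chromen-2-one (target)
Conditions: AcOH/H2O 4:1, 45 °C
Reagents that add atoms: none
Why: Acid-catalysed hydrolysis of the isopropylidene ketal frees the secondary and tertiary hydroxyls; mild aqueous acetic acid should leave the lactone, the exocyclic alkene, the aryl ether and the coumarin intact and not ionise the tertiary alcohol.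

**Compound list**

1 | pent-1-en-4-yne | C#CCC=C | starting material
2 | dimethyl[(1E)-2-methylpenta-1,4-dien-1-yl]alane | C=CC/C(C)=C/[Al](C)C | intermediate
3 | lithium butyl(dimethyl)[(1E)-2-methylpenta-1,4-dien-1-yl]aluminate | [Li+].C=CC/C(C)=C/[Al-](C)(C)CCCC | intermediate
4 | (2E)-3-methylhexa-2,5-dien-1-ol | C=CC/C(C)=C/CO | intermediate
5 | [(2R,3R)-3-methyl-3-(prop-2-en-1-yl)oxiran-2-yl]methanol | C=CC[C@@]1(C)O[C@@H]1CO | intermediate
6 | tert-butyl{[(2R,3R)-3-methyl-3-(prop-2-en-1-yl)oxiran-2-yl]methoxy}diphenylsilane | C=CC[C@@]1(C)O[C@@H]1CO[Si](c2ccccc2)(c2ccccc2)C(C)(C)C | intermediate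
7 | (2R,3S)-1-[(tert-butyldiphenylsilyl)oxy]-3-methylhex-5-ene-2,3-diol | C=CC[C@](C)(O)[C@H](O)CO[Si](c1ccccc1)(c1ccccc1)C(C)(C)C | intermediate
8 | tert-butyl{[(4R,5S)-2,2,5-trimethyl-5-(prop-2-en-1-yl)-1,3-dioxolan-4-yl]methoxy}diphenylsilane | C=CC[C@]1(C)OC(C)(C)O[C@@H]1CO[Si](c2ccccc2)(c2ccccc2)C(C)(C)C | intermediate
9 | 3-[(4S,5R)-5-{[(tert-butyldiphenylsilyl)oxy]methyl}-2,2,4-trimethyl-1,3-dioxolan-4-yl]propane-1,2-diol (both C2 epimers) | OCC(O)C[C@]1(C)OC(C)(C)O[C@@H]1CO[Si](c2ccccc2)(c2ccccc2)C(C)(C)C | intermediate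
10 | 2-[(4S,5R)-5-{[(tert-butyldiphenylsilyl)oxy]methyl}-2,2,4-trimethyl-1,3-dioxolan-4-yl]acetaldehyde | O=CC[C@]1(C)OC(C)(C)O[C@@H]1CO[Si](c2ccccc2)(c2ccccc2)C(C)(C)C | intermediate
11 | 2-[(trimethylsilyl)methyl]allyl acetate | CC(=O)OCC(=C)C[Si](C)(C)C | starting material
12 | palladium–trimethylenemethane zwitterion (ligands omitted) | [CH2-]C(=C)C[Pd+] | intermediate
13 | alkoxide π-allylpalladium adduct (ligands omitted) | [O-][C@@H](CC(=C)C[Pd+])C[C@]1(C)OC(C)(C)O[C@@H]1CO[Si](c2ccccc2)(c2ccccc2)C(C)(C)C | intermediate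
14 | tert-butyl{[(4R,5S)-2,2,5-trimethyl-5-{[(2S)-4-methylideneoxolan-2-yl]methyl}-1,3-dioxolan-4-yl]methoxy}diphenylsilane | C=C1C[C@@H](C[C@]2(C)OC(C)(C)O[C@@H]2CO[Si](c3ccccc3)(c3ccccc3)C(C)(C)C)OC1 | intermediate
15 | [(4R,5S)-2,2,5-trimethyl-5-{[(2S)-4-methylideneoxolan-2-yl]methyl}-1,3-dioxolan-4-yl]methanol | C=C1C[C@@H](C[C@]2(C)OC(C)(C)O[C@@H]2CO)OC1 | intermediate
16 | umbelliferone (7-hydroxy-2H-chromen-2-one) | Oc1ccc2ccc(=O)oc2c1 | starting material
17 | 7-{[(4R,5S)-2,2,5-trimethyl-5-{[(2S)-4-methylideneoxolan-2-yl]methyl}-1,3-dioxolan-4-yl]methoxy}-2H-chromen-2-one | C=C1C[C@@H](C[C@]2(C)OC(C)(C)O[C@@H]2COc3ccc4ccc(=O)oc4c3)OC1 | intermediate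
18 | 7-{[(4R,5S)-2,2,5-trimethyl-5-{[(2S)-4-methylidene-5-oxooxolan-2-yl]methyl}-1,3-dioxolan-4-yl]methoxy}-2H-chromen-2-one | C=C1C[C@@H](C[C@]2(C)OC(C)(C)O[C@@H]2COc3ccc4ccc(=O)oc4c3)OC1=O | intermediate
19 | 7-{[(2R,3S)-2,3-dihydroxy-3-methyl-4-[(2S)-4-methylidene-5-oxooxolan-2-yl]butyl]oxy}-2H-chromen-2-one | C=C1C[C@@H](C[C@](C)(O)[C@H](O)COc2ccc3ccc(=O)oc3c2)OC1=O | target

**Step count**

Total step count: 11. Longest linear sequence: 11 steps (1 to 19).

**Steps most likely to fail**

Step 7. The ligand has to override a remote quaternary centre on an aliphatic aldehyde, so facial selectivity at C5' may be low or of the wrong sense. The basic zwitterion may also deprotonate C4', leading to self-condensation or β-elimination of the C3' oxygen. The fallback sets out from aldehyde 10 and comes back at 14, building the same two bonds one after the other with reagent control. Aldehyde 10 is treated at −78 °C in CH2Cl2 with a chiral 2-bromoallylborane, made from tributyl(2-bromoprop-2-en-1-yl)stannane and the B-bromo-1,3,2-diazaborolidine of N,N'-ditosyl-1,2-diphenylethane-1,2-diamine (antipode chosen for the required face). This should give (2R)-4-bromo-1-[(4S,5R)-5-{[(tert-butyldiphenylsilyl)oxy]methyl}-2,2,4-trimethyl-1,3-dioxolan-4-yl]pent-4-en-2-ol F1. Stille coupling of the vinyl bromide with (tributylstannyl)methanol (Pd(PPh3)4, dioxane, 90 °C) would give (4S)-5-[(4S,5R)-5-{[(tert-butyldiphenylsilyl)oxy]methyl}-2,2,4-trimethyl-1,3-dioxolan-4-yl]-2-methylidenepentane-1,4-diol F2. Selective tosylation of the primary allylic hydroxyl (TsCl, Et3N, CH2Cl2, 0 °C) and 5-exo-tet closure by the C5' alkoxide (KOtBu, THF) then give 14 without breaking the C5'–O bond.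

Step 10. Oxidation may also occur at C6', the double bond may migrate into the ring to give the butenolide, or the large excess of chromium reagent may degrade the material. The fallback sets out from aldehyde 10 and comes back at 18, bringing C9' in at the ester oxidation level so that no allylic oxidation is needed. An indium-mediated Barbier reaction of 10 with ethyl 2-(bromomethyl)acrylate (In, THF/H2O, rt) should give ethyl (4S)-5-[(4S,5R)-5-{[(tert-butyldiphenylsilyl)oxy]methyl}-2,2,4-trimethyl-1,3-dioxolan-4-yl]-4-hydroxy-2-methylidenepentanoate F3 together with its C4 epimer. Lactonisation (PPTS cat., toluene, 60 °C) and chromatographic removal of the wrong epimer would give (5S)-5-{[(4S,5R)-5-{[(tert-butyldiphenylsilyl)oxy]methyl}-2,2,4-trimethyl-1,3-dioxolan-4-yl]methyl}-3-methylideneoxolan-2-one F4. Desilylation with HF·pyridine buffered with pyridine in THF gives (5S)-5-{[(4S,5R)-5-(hydroxymethyl)-2,2,4-trimethyl-1,3-dioxolan-4-yl]methyl}-3-methylideneoxolan-2-one F5, and Mitsunobu etherification with umbelliferone 16 (PPh3, DIAD, THF) gives 18. The price is that C5' is no longer set by a catalyst.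

Step 4. Partial ionisation to a tertiary cation at C3' would erode the inversion and give the 2',3'-syn diol. Some attack at C2' would lead into the enantiomeric series and lower the enantiomeric purity, and the acid may loosen the silyl ether. The fallback sets out from epoxy alcohol 5 and comes back at diol 7, using a hydroxyl-directed, titanium-templated opening in place of free acid. Benzoic acid and Ti(OiPr)4 (1.5 equiv) in CH2Cl2 at rt should deliver the carboxylate to C3' of the titanium-bound epoxy alkoxide with inversion, giving (2R,3S)-1,2-dihydroxy-3-methylhex-5-en-3-yl benzoate F6 (acyl migration among the hydroxyls is harmless). Methanolysis (K2CO3, MeOH) gives (2R,3S)-3-methylhex-5-ene-1,2,3-triol F7, and selective silylation of the primary hydroxyl (TBDPSCl, imidazole, CH2Cl2, 0 °C) gives 7.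

**Further compounds**

F1 | step 7 | (2R)-4-bromo-1-[(4S,5R)-5-{[(tert-butyldiphenylsilyl)oxy]methyl}-2,2,4-trimethyl-1,3-dioxolan-4-yl]pent-4-en-2-ol | C=C(Br)C[C@H](O)C[C@]1(C)OC(C)(C)O[C@@H]1CO[Si](c2ccccc2)(c2ccccc2)C(C)(C)C
F2 | step 7 | (4S)-5-[(4S,5R)-5-{[(tert-butyldiphenylsilyl)oxy]methyl}-2,2,4-trimethyl-1,3-dioxolan-4-yl]-2-methylidenepentane-1,4-diol | C=C(CO)C[C@H](O)C[C@]1(C)OC(C)(C)O[C@@H]1CO[Si](c2ccccc2)(c2ccccc2)C(C)(C)C
F3 | step 10 | ethyl (4S)-5-[(4S,5R)-5-{[(tert-butyldiphenylsilyl)oxy]methyl}-2,2,4-trimethyl-1,3-dioxolan-4-yl]-4-hydroxy-2-methylidenepentanoate | C=C(C(=O)OCC)C[C@H](O)C[C@]1(C)OC(C)(C)O[C@@H]1CO[Si](c2ccccc2)(c2ccccc2)C(C)(C)C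
F4 | step 10 | (5S)-5-{[(4S,5R)-5-{[(tert-butyldiphenylsilyl)oxy]methyl}-2,2,4-trimethyl-1,3-dioxolan-4-yl]methyl}-3-methylideneoxolan-2-one | C=C1C[C@@H](C[C@]2(C)OC(C)(C)O[C@@H]2CO[Si](c3ccccc3)(c3ccccc3)C(C)(C)C)OC1=O
F5 | step 10 | (5S)-5-{[(4S,5R)-5-(hydroxymethyl)-2,2,4-trimethyl-1,3-dioxolan-4-yl]methyl}-3-methylideneoxolan-2-one | C=C1C[C@@H](C[C@]2(C)OC(C)(C)O[C@@H]2CO)OC1=O
F6 | step 4 | (2R,3S)-1,2-dihydroxy-3-methylhex-5-en-3-yl benzoate | C=CC[C@](C)(OC(=O)c1ccccc1)[C@H](O)CO
F7 | step 4 | (2R,3S)-3-methylhex-5-ene-1,2,3-triol | C=CC[C@](C)(O)[C@H](O)CO
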